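The benzene ring (C1 carries the ester, C2 and C6 are CH, C3 and C5 carry the prenyl groups, C4 carries OH) has a mirror plane through C1 and C4. Cutting C2–C3 and C5–C6 divides it into C3–C4–C5, a symmetric ketone with both prenyl groups in place, and C2–C1–C6, a 2-(alkoxycarbonyl)malonaldehyde with the ester in place.
The ketone is cut further at its two prenyl–Cα bonds (diethyl 3-oxopentanedioate, prenyl bromide). The malonaldehyde ester is cut at one C1–CHO bond (ethyl formate) and at the acyl–oxygen bond ((E)-3-ethoxyacryloyl chloride, terpinen-4-ol).
Forward, a two-step ketone branch and a three-step ester branch meet in the last step. The cyclohexene ring is bought; the benzene ring is the only ring made and arises last, directly as the free phenol, so no phenol is prenylated and no protecting group is carried.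
The one stereocentre, the quaternary (R)-carbinol carbon, comes from (R)-(−)-terpinen-4-ol. Only its O–H bond reacts, its C–O bond is never broken, and strong acid is kept out of the ester branch.
Key step: step 6

Assumption: (R)-(−)-terpinen-4-ol is taken in enantiopure commercial grade, since no later step can raise the enantiomeric purity.
Remark: (R)-terpinen-4-yl stands for (1R)-4-methyl-1-(propan-2-yl)cyclohex-3-en-1-yl. Enol, enolate and push–pull C=C bonds that equilibrate freely, and labile α-centres of β-dicarbonyl compounds, are written without configuration.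

Step 1
Reactants: 1 diethyl 3-oxopentanedioate; 2 prenyl bromide (1-bromo-3-methylbut-2-ene)
Product: 4 diethyl 2,4-bis(3-methylbut-2-en-1-yl)-3-oxopentanedioate, via monoprenylated keto diester 3 (not isolated)
Conditions: NaH (1.0 equiv), THF, 0 °C, then 2 (1.0 equiv), 0 °C → rt; the same two additions once more in the same flask
Reagents that add atoms: 2 prenyl bromide, CC(C)=CCBr
Why: This is the classical α,α'-dialkylation of a 3-oxoglutarate, in which the unsubstituted CH2 of 3 is the more acidic and less hindered site, so the second enolate should form and be alkylated at C4 and not at C2, while the primary allylic bromide reacts by SN2 at its CH2 end.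

Step 2
Reactants: 4 diethyl 2,4-bis(3-methylbut-2-en-1-yl)-3-oxopentanedioate
Product: 6 2,10-dimethylundeca-2,9-dien-6-one, via monodecarboxylated keto ester 5 (not isolated)
Conditions: LiCl, H2O, DMSO, 150 °C
Reagents that add atoms: none
Why: Krapcho dealkoxycarbonylation of an α-monosubstituted β-keto ester should run twice under neutral conditions, which spares the acid-sensitive trisubstituted alkenes and removes both α-stereocentres.

Step 3
Reactants: 7 (R)-(−)-terpinen-4-ol, (1R)-4-methyl-1-(propan-2-yl)cyclohex-3-en-1-ol; 8 (E)-3-ethoxyacryloyl chloride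
Product: 10 (R)-terpinen-4-yl (E)-3-ethoxyprop-2-enoate, via lithium (R)-terpinen-4-oxide 9 (not isolated)
Conditions: n-BuLi, THF, −78 → 0 °C; then 8, 0 °C → rt
Reagents that add atoms: 8 (E)-3-ethoxyacryloyl chloride, CCO/C=C/C(=O)Cl
Why: O-acylation of a preformed lithium tert-alkoxide with an acid chloride is the standard route to esters of hindered, acid-sensitive tertiary alcohols; 8, unlike an activated 3,3-dialkoxypropanoic acid, can neither form a ketene nor lose alcohol by E1cB, and because only the O–H bond reacts the (R)-centre is retained.

Step 4
Reactants: 10 (R)-terpinen-4-yl (E)-3-ethoxyprop-2-enoate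
Product: 11 (R)-terpinen-4-yl 3,3-diethoxypropanoate
Conditions: K2CO3 (0.3 equiv), anhydrous EtOH, rt
Reagents that add atoms: ethanol, CCO
Why: Base-catalysed oxa-Michael addition of an alcohol to a 3-alkoxyacrylate gives the 3,3-dialkoxypropanoate under equilibrium control in excess alcohol, and carbonate in ethanol at room temperature is too weak to transesterify the shielded tertiary ester.

Step 5
Reactants: 11 (R)-terpinen-4-yl 3,3-diethoxypropanoate; 12 ethyl formate
Product: 14 (R)-terpinen-4-yl 2-formyl-3-oxopropanoate, via sodium formyl-acetal enolate 13 (not isolated)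
Conditions: NaH, 12 (excess), cat. EtOH, THF, 0 → 40 °C; then ice-cold 1 M HCl to pH 3, Et2O, 0 °C; concentrated cold and used at once
Reagents that add atoms: 12 ethyl formate, CCOC=O; water, O
Why: The crossed Claisen condensation (C-formylation) of a 3,3-dialkoxypropanoate with a non-enolisable formate is driven by formation of the stabilised enolate 13, whose acetal is activated by the neighbouring enol and should fall apart in cold dilute acid much faster than a tertiary alkyl ester ionises.

Step 6
Reactants: 6 2,10-dimethylundeca-2,9-dien-6-one; 14 (R)-terpinen-4-yl 2-formyl-3-oxopropanoate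
Product: 18 (R)-terpinen-4-yl 4-hydroxy-3,5-bis(3-methylbut-2-en-1-yl)benzoate (CNP0120997.1), via sodium malonaldehyde enolate 15 (not isolated), via acyclic enone-aldehyde 16 (not isolated), via cyclohexa-2,5-dienone tautomer 17 (not isolated)
Conditions: NaOH (3 equiv), 6 (1.5 equiv), EtOH–H2O 4:1, 0 → 40 °C, 2–4 d; then AcOH to pH 6
Reagents that add atoms: none
Why: This is the classical phenol synthesis from a ketone with two α-methylene groups and a 2-substituted malonaldehyde (known for nitro- and alkoxycarbonylmalonaldehydes), mechanistically a double aldol condensation: hydroxide reversibly enolises 6, the enolate adds to a formyl carbon of 15, and loss of water gives 16 (bond C2–C3). The second α-carbon then attacks the remaining formyl group in a favoured 6-(enolendo)-exo-trig aldol closure (bond C5–C6), and the cis geometry this needs is reached because 16 equilibrates through its delocalised dienolate. Loss of the second water gives the cross-conjugated dienone 17, whose doubly vinylogous, ester-activated C1–H is removed at once, so the sequence ends irreversibly in the phenolate of 18 and pulls the unfavourable pre-equilibria forward. No stereocentre is created, and the existing quaternary carbinol centre has no acidic hydrogen and no bond that breaks, so it cannot be scrambled. Regiochemistry is not an issue because both partners are twofold symmetric and each α-carbon of 6 carries exactly the two hydrogens that leave as water; the selectivity needed is chemoselectivity for cross-condensation over self-aldolisation of 6 (reversible and sterically disfavoured) and over hydroxide attack on the ester (blocked by the tertiary, isopropyl-flanked alkoxy group). Because 15 is an anion and therefore a sluggish electrophile, hydroxide instead of a weak amine base, an excess of recoverable 6, high concentration and a reaction time of days are planned.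

Compound list
1 | diethyl 3-oxopentanedioate | CCOC(=O)CC(=O)CC(=O)OCC | starting material
2 | prenyl bromide (1-bromo-3-methylbut-2-ene) | CC(C)=CCBr | starting material
3 | diethyl 2-(3-methylbut-2-en-1-yl)-3-oxopentanedioate (racemic, not isolated) | CCOC(=O)CC(=O)C(CC=C(C)C)C(=O)OCC | intermediate
4 | diethyl 2,4-bis(3-methylbut-2-en-1-yl)-3-oxopentanedioate (diastereomer mixture, both centres lost in step 2) | CCOC(=O)C(CC=C(C)C)C(=O)C(CC=C(C)C)C(=O)OCC | intermediate
5 | ethyl 7-methyl-2-(3-methylbut-2-en-1-yl)-3-oxooct-6-enoate (racemic, not isolated) | CCOC(=O)C(CC=C(C)C)C(=O)CCC=C(C)C | intermediate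
6 | 2,10-dimethylundeca-2,9-dien-6-one | CC(C)=CCCC(=O)CCC=C(C)C | intermediate
7 | (R)-(−)-terpinen-4-ol, (1R)-4-methyl-1-(propan-2-yl)cyclohex-3-en-1-ol | O[C@@]1(C(C)C)CC=C(C)CC1 | starting material
8 | (E)-3-ethoxyacryloyl chloride | CCO/C=C/C(=O)Cl | starting material
9 | lithium (R)-terpinen-4-oxide (not isolated) | [Li+].[O-][C@@]1(C(C)C)CC=C(C)CC1 | intermediate
10 | (R)-terpinen-4-yl (E)-3-ethoxyprop-2-enoate | CCO/C=C/C(=O)O[C@@]1(C(C)C)CC=C(C)CC1 | intermediate
11 | (R)-terpinen-4-yl 3,3-diethoxypropanoate | CCOC(CC(=O)O[C@@]1(C(C)C)CC=C(C)CC1)OCC | intermediate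
12 | ethyl formate | CCOC=O | starting material
13 | sodium 2-(diethoxymethyl)-3-oxo-3-[(R)-terpinen-4-yloxy]prop-1-en-1-olate (not isolated) | [Na+].[O-]C=C(C(OCC)OCC)C(=O)O[C@@]1(C(C)C)CC=C(C)CC1 | intermediate
14 | (R)-terpinen-4-yl 2-formyl-3-oxopropanoate (present largely as its chelated enol) | O=CC(C=O)C(=O)O[C@@]1(C(C)C)CC=C(C)CC1 | intermediate
15 | sodium 2-formyl-3-oxo-3-[(R)-terpinen-4-yloxy]prop-1-en-1-olate (not isolated) | [Na+].[O-]C=C(C=O)C(=O)O[C@@]1(C(C)C)CC=C(C)CC1 | intermediate
16 | (R)-terpinen-4-yl 2-formyl-9-methyl-4-(3-methylbut-2-en-1-yl)-5-oxodeca-3,8-dienoate (C2 and the 3,4-alkene labile, not isolated) | CC(C)=CCCC(=O)C(CC=C(C)C)=CC(C=O)C(=O)O[C@@]1(C(C)C)CC=C(C)CC1 | intermediate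
17 | (R)-terpinen-4-yl 3,5-bis(3-methylbut-2-en-1-yl)-4-oxocyclohexa-2,5-diene-1-carboxylate (not isolated) | CC(C)=CCC1=CC(C(=O)O[C@@]2(C(C)C)CC=C(C)CC2)C=C(CC=C(C)C)C1=O | intermediate
18 | (R)-terpinen-4-yl 4-hydroxy-3,5-bis(3-methylbut-2-en-1-yl)benzoate, CNP0120997.1 | CC(C)=CCc1cc(C(=O)O[C@@]2(C(C)C)CC=C(C)CC2)cc(CC=C(C)C)c1O | target

Total step count: 6. Longest linear sequence: 4 steps (steps 3, 4, 5 and 6, from 7 to 18). The ketone branch (steps 1 and 2) joins in step 6.

Steps most likely to fail

Step 6. The condensation may stall. Hydroxide enolises the ketone only to a trace, the electrophile is a delocalised anion, and slow deformylation of that anion can outrun C–C bond formation. The fallback forms the same two ring bonds but replaces the anionic electrophile by a neutral one.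
- It sets out from 14 (and 6). Dimethylamine (THF, MgSO4, 0 °C → rt) should condense with 14 to give the neutral enaminal (R)-terpinen-4-yl 3-(dimethylamino)-2-formylprop-2-enoate F1.
- F1 is added to the potassium enolate of 6 (KOt-Bu, THF, 0 → 50 °C). Aldol addition and dehydration should give the neutral dienaminone (R)-terpinen-4-yl 2-[(dimethylamino)methylidene]-9-methyl-4-(3-methylbut-2-en-1-yl)-5-oxodeca-3,8-dienoate F2.
- A single further deprotonation of F2 gives an enolate that closes onto the CH–NMe2 carbon. This can be seen as conjugate addition–elimination, or as 6π-electrocyclisation of the trienolate followed by loss of dimethylamine.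
- Tautomerisation brings the sequence back to the route at 18.

Step 5. Formylation may be eroded by E1cB loss of ethoxide from the ester enolate and by slow transesterification with ethoxide. In the acidic unmasking the tertiary ester may ionise with loss of the terpinenyl group, helped by the acidity of the product itself. The fallback uses neither an ester enolate nor acid.
- It sets out from 10. Dimethylamine (EtOH, 60 °C) should replace ethoxide by addition–elimination to give (R)-terpinen-4-yl (E)-3-(dimethylamino)prop-2-enoate F3.
- Vilsmeier–Haack formylation with (chloromethylene)dimethyliminium chloride (from DMF and oxalyl chloride), buffered with 2,6-lutidine in CH2Cl2 at 0 °C, should give the vinamidinium salt [3-(dimethylamino)-2-{[(R)-terpinen-4-yl]oxycarbonyl}prop-2-en-1-ylidene]dimethylammonium chloride F4.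
- Aqueous NaOH (0 °C → rt) hydrolyses both C–N termini, passing through F1.
- This comes back to the route at the sodium salt 15, which enters step 6 directly.

Step 3. Acylation may be too slow. The alkoxide oxygen is flanked by the isopropyl group and the ring, and the vinylogous carbonate-type chloride is a tempered electrophile. Attack at its β-carbon, or simple return of the alcohol on work-up, could then prevail. The fallback attaches the smallest acyl group first and grows the three-carbon unit on the ester.
- It sets out from 7. Ac2O, Et3N and DMAP (CH2Cl2, rt → 40 °C) should give (R)-terpinen-4-yl acetate F5.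
- LiN(i-Pr)2 (THF, −78 °C) followed by 12 should give (R)-terpinen-4-yl 3-oxopropanoate F6.
- F6 is taken on crude with triethyl orthoformate, EtOH and catalytic pyridinium p-toluenesulfonate (rt).
- This comes back to the route at acetal 11.

Further compounds
F1 | step 6 | (R)-terpinen-4-yl 3-(dimethylamino)-2-formylprop-2-enoate | CN(C)C=C(C=O)C(=O)O[C@@]1(C(C)C)CC=C(C)CC1
F2 | step 6 | (R)-terpinen-4-yl 2-[(dimethylamino)methylidene]-9-methyl-4-(3-methylbut-2-en-1-yl)-5-oxodeca-3,8-dienoate | CC(C)=CCCC(=O)C(CC=C(C)C)=CC(=CN(C)C)C(=O)O[C@@]1(C(C)C)CC=C(C)CC1
F3 | step 5 | (R)-terpinen-4-yl (E)-3-(dimethylamino)prop-2-enoate | CN(C)/C=C/C(=O)O[C@@]1(C(C)C)CC=C(C)CC1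
F4 | step 5 | [3-(dimethylamino)-2-{[(R)-terpinen-4-yl]oxycarbonyl}prop-2-en-1-ylidene]dimethylammonium chloride | CN(C)C=C(C=[N+](C)C)C(=O)O[C@@]1(C(C)C)CC=C(C)CC1.[Cl-]
F5 | step 3 | (R)-terpinen-4-yl acetate | CC(=O)O[C@@]1(C(C)C)CC=C(C)CC1
F6 | step 3 | (R)-terpinen-4-yl 3-oxopropanoate | O=CCC(=O)O[C@@]1(C(C)C)CC=C(C)CC1
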